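**Retrosynthetic overview**

1. The target comes from its 7,4',7'',3''',4'''-pentamethyl ether by cleavage of five methyl ethers; that ether comes from the 5,5''-dideoxy biflavone by twofold carbonyl-directed C–H oxygenation at C5 and C5''.
2. Feature: the hydroxyls on C5 (apigenin half) and C5'' (luteolin half) each sit peri to the C4 or C4'' carbonyl of a pyranone ring C. Without them each ring A carries oxygen only at C7 and at C8a (O1), so the one carbon flanked by two oxygens is C8, the axis carbon, and no 6-linked isomer can form.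
3. The dideoxy biflavone comes from closing ring C of the luteolin half (Claisen–Schmidt with 3,4-dimethoxybenzaldehyde, then I2/DMSO) on an acetyl group placed by Friedel–Crafts acetylation/ortho-demethylation on an 8-(2,6-dimethoxyphenyl)flavone; the C8–C8'' axis comes from Suzuki coupling of an 8-bromoflavone with 2,6-dimethoxyphenylboronic acid.
4. The 8-bromoflavone comes from closing ring C of the apigenin half (Claisen–Schmidt with 4-methoxybenzaldehyde, then I2/DMSO) after acetylation/ortho-demethylation of 2-bromo-1,3-dimethoxybenzene. The halves are built one after the other, so no symmetrical bis-acetophenone has to be differentiated.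
5. Ring order: ring A of the apigenin half (bought), ring C of the apigenin half, ring A of the luteolin half (joined through the axis), ring C of the luteolin half; both rings B arrive with the aldehydes.

Key step: step 8

Assumption: the target has no stereocentre and its SMILES gives no descriptor for the 8,8'' axis, so the axis is left unspecified and compounds 9 to 16 are made as racemates about it.

**Step 1**
Reactants: 1 2-bromo-1,3-dimethoxybenzene
Product: 3 1-(3-bromo-2-hydroxy-4-methoxyphenyl)ethan-1-one, via 1-(3-bromo-2,4-dimethoxyphenyl)ethan-1-one 2 (not isolated)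
Conditions: AcCl (1.2 equiv), AlCl3 (2.5 equiv), CH2Cl2, 0 °C → 40 °C; aq. HCl
Reagents that add atoms: acetyl chloride, CC(=O)Cl
Why: Friedel–Crafts acylation enters the only activated position type (ortho to one methoxy, para to the other), and excess AlCl3 then cleaves only the crowded methoxy ortho to the new ketone through a six-membered aluminium chelate (chelation-controlled ortho-demethylation).

**Step 2**
Reactants: 3 1-(3-bromo-2-hydroxy-4-methoxyphenyl)ethan-1-one; 4 4-methoxybenzaldehyde
Product: 5 (E)-1-(3-bromo-2-hydroxy-4-methoxyphenyl)-3-(4-methoxyphenyl)prop-2-en-1-one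
Conditions: KOH (aq. 50 %), EtOH, rt; then dil. HCl
Reagents that add atoms: none
Why: Claisen–Schmidt condensation of a methyl ketone with a non-enolisable aldehyde, in which E1cB dehydration of the aldol gives the thermodynamically preferred E-enone.

**Step 3**
Reactants: 5 (E)-1-(3-bromo-2-hydroxy-4-methoxyphenyl)-3-(4-methoxyphenyl)prop-2-en-1-one
Product: 6 8-bromo-7-methoxy-2-(4-methoxyphenyl)-4H-chromen-4-one
Conditions: I2 (10 mol %), DMSO, 130 °C
Reagents that add atoms: none
Why: Iodine-catalysed oxidative cyclisation of a 2'-hydroxychalcone to the flavone with DMSO as terminal oxidant, a standard flavone synthesis; ring A is protected from iodination by its ketone and bromine.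

**Step 4**
Reactants: 6 8-bromo-7-methoxy-2-(4-methoxyphenyl)-4H-chromen-4-one; 7 2,6-dimethoxyphenylboronic acid (2 equiv)
Product: 8 8-(2,6-dimethoxyphenyl)-7-methoxy-2-(4-methoxyphenyl)-4H-chromen-4-one
Conditions: Pd(OAc)2 (5 mol %), SPhos (2-dicyclohexylphosphino-2',6'-dimethoxybiphenyl, 10 mol %), K3PO4, toluene/H2O 10:1, 100 °C
Reagents that add atoms: none
Why: Suzuki–Miyaura coupling in which the bulky dialkylbiarylphosphine gives a monoligated zerovalent palladium able to join two doubly ortho-oxygenated partners, with excess boronic acid offsetting protodeboronation.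

**Step 5**
Reactants: 8 8-(2,6-dimethoxyphenyl)-7-methoxy-2-(4-methoxyphenyl)-4H-chromen-4-one
Product: 10 8-(3-acetyl-2-hydroxy-6-methoxyphenyl)-7-methoxy-2-(4-methoxyphenyl)-4H-chromen-4-one, via 8-(3-acetyl-2,6-dimethoxyphenyl)-7-methoxy-2-(4-methoxyphenyl)-4H-chromen-4-one 9 (not isolated)
Conditions: AcCl (1.5 equiv), AlCl3 (4 equiv), CH2Cl2, 0 °C → 40 °C; aq. HCl
Reagents that add atoms: acetyl chloride, CC(=O)Cl
Why: Friedel–Crafts acylation should pick C3 of the twisted 2,6-dimethoxyphenyl ring, the only ring not deactivated by the AlCl3-bound pyranone, and chelation-controlled ortho-demethylation then frees only the methoxy between the acetyl group and the axis, since the 7- and 4'-methoxy groups cannot chelate.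

**Step 6**
Reactants: 10 8-(3-acetyl-2-hydroxy-6-methoxyphenyl)-7-methoxy-2-(4-methoxyphenyl)-4H-chromen-4-one; 11 3,4-dimethoxybenzaldehyde
Product: 12 8-{3-[(E)-3-(3,4-dimethoxyphenyl)prop-2-enoyl]-2-hydroxy-6-methoxyphenyl}-7-methoxy-2-(4-methoxyphenyl)-4H-chromen-4-one
Conditions: KOH (aq. 50 %), EtOH/THF, rt; then dil. HCl
Reagents that add atoms: none
Why: Claisen–Schmidt condensation at the only enolisable ketone gives the E-enone by E1cB dehydration, and the existing flavone tolerates hydroxide at room temperature.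

**Step 7**
Reactants: 12 8-{3-[(E)-3-(3,4-dimethoxyphenyl)prop-2-enoyl]-2-hydroxy-6-methoxyphenyl}-7-methoxy-2-(4-methoxyphenyl)-4H-chromen-4-one
Product: 13 2-(3,4-dimethoxyphenyl)-7-methoxy-8-[7-methoxy-2-(4-methoxyphenyl)-4-oxo-4H-chromen-8-yl]-4H-chromen-4-one (5,5''-dideoxy pentamethyl ether)
Conditions: I2 (10 mol %), DMSO, 130 °C
Reagents that add atoms: none
Why: The same iodine-catalysed oxidative cyclisation of a 2'-hydroxychalcone closes the second pyranone through the phenol next to the axis, which fixes the 8,8'' linkage.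

**Step 8**
Reactants: 13 5,5''-dideoxy pentamethyl ether
Product: 15 2-(3,4-dimethoxyphenyl)-5-hydroxy-8-[5-hydroxy-7-methoxy-2-(4-methoxyphenyl)-4-oxo-4H-chromen-8-yl]-7-methoxy-4H-chromen-4-one, via 5,5''-bis(trifluoroacetate) ester 14 (not isolated)
Conditions: [RuCl2(p-cymene)]2 (10 mol %), PhI(OCOCF3)2 (4 equiv), CF3CO2H/(CF3CO)2O 3:1, 80 °C; then aq. NaHCO3/MeOH, rt
Reagents that add atoms: bis(trifluoroacetoxy)iodobenzene, FC(F)(F)C(=O)OI(OC(=O)C(F)(F)F)c1ccccc1 (its trifluoroacetate oxygen stays as the phenol oxygen; the carboxylate exchanges with the trifluoroacetic acid medium, OC(=O)C(F)(F)F)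
Why: Chloride/trifluoroacetate exchange gives a cationic divalent ruthenium carboxylate that binds the C4 (and C4'') carbonyl oxygen, and carboxylate-assisted metalation of the peri C5–H (C5''–H) gives a five-membered ruthenacycle (Ru–O=C4–C4a–C5). PhI(OCOCF3)2 oxidises this to a tetravalent ruthenium aryl trifluoroacetate, C–O reductive elimination releases the aryl trifluoroacetate and returns divalent ruthenium, and the esters of 14 are hydrolysed on work-up. The closest known reaction is the ruthenium-catalysed carbonyl-directed C5–H hydroxylation of flavones and chromones (ketone-directed ortho C–H oxygenation) with this catalyst and oxidant, run here on two independent, mutually twisted flavone units with a doubled charge of oxidant. No ring is closed and no stereocentre is formed; the two new bonds are C5–O and C5''–O. The step must choose C5 and C5'' over C6, C6'', C3, C3'' and the methoxylated rings B, and the chelate geometry secures this because a carbonyl-bound metal reaches only the peri C–H. Protonation of the pyranones in CF3CO2H lowers the electron density of all rings toward the trivalent-iodine oxidant, and trifluoroacetylation of each new phenol in the anhydride medium guards it against further oxidation.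

**Step 9**
Reactants: 15 5,5''-dihydroxy pentamethyl ether
Product: 16 2-(3,4-dihydroxyphenyl)-8-[5,7-dihydroxy-2-(4-hydroxyphenyl)-4-oxo-4H-chromen-8-yl]-5,7-dihydroxy-4H-chromen-4-one (target)
Conditions: BBr3 (15 equiv), CH2Cl2, −78 °C → rt; H2O
Reagents that add atoms: none
Why: Lewis-acid cleavage of aryl methyl ethers by BBr3 removes all five methyl groups, and keeping the temperature low avoids acid-promoted Wessely–Moser ring opening and reclosure that would move the linkage from C8 to C6.

**Compound list**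

1 | 2-bromo-1,3-dimethoxybenzene | COc1cccc(OC)c1Br | starting material
2 | 1-(3-bromo-2,4-dimethoxyphenyl)ethan-1-one | CC(=O)c1ccc(OC)c(Br)c1OC | intermediate
3 | 1-(3-bromo-2-hydroxy-4-methoxyphenyl)ethan-1-one | CC(=O)c1ccc(OC)c(Br)c1O | intermediate
4 | 4-methoxybenzaldehyde | COc1ccc(C=O)cc1 | starting material
5 | (E)-1-(3-bromo-2-hydroxy-4-methoxyphenyl)-3-(4-methoxyphenyl)prop-2-en-1-one | COc1ccc(/C=C/C(=O)c2ccc(OC)c(Br)c2O)cc1 | intermediate
6 | 8-bromo-7-methoxy-2-(4-methoxyphenyl)-4H-chromen-4-one | COc1ccc(cc1)-c1cc(=O)c2ccc(OC)c(Br)c2o1 | intermediate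
7 | 2,6-dimethoxyphenylboronic acid | COc1cccc(OC)c1B(O)O | starting material
8 | 8-(2,6-dimethoxyphenyl)-7-methoxy-2-(4-methoxyphenyl)-4H-chromen-4-one | COc1ccc(cc1)-c1cc(=O)c2ccc(OC)c(c2o1)-c1c(OC)cccc1OC | intermediate
9 | 8-(3-acetyl-2,6-dimethoxyphenyl)-7-methoxy-2-(4-methoxyphenyl)-4H-chromen-4-one | COc1ccc(cc1)-c1cc(=O)c2ccc(OC)c(c2o1)-c1c(OC)ccc(C(C)=O)c1OC | intermediate
10 | 8-(3-acetyl-2-hydroxy-6-methoxyphenyl)-7-methoxy-2-(4-methoxyphenyl)-4H-chromen-4-one | COc1ccc(cc1)-c1cc(=O)c2ccc(OC)c(c2o1)-c1c(OC)ccc(C(C)=O)c1O | intermediate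
11 | 3,4-dimethoxybenzaldehyde | COc1ccc(C=O)cc1OC | starting material
12 | 8-{3-[(E)-3-(3,4-dimethoxyphenyl)prop-2-enoyl]-2-hydroxy-6-methoxyphenyl}-7-methoxy-2-(4-methoxyphenyl)-4H-chromen-4-one | COc1ccc(cc1)-c1cc(=O)c2ccc(OC)c(c2o1)-c1c(OC)ccc(C(=O)/C=C/c2ccc(OC)c(OC)c2)c1O | intermediate
13 | 2-(3,4-dimethoxyphenyl)-7-methoxy-8-[7-methoxy-2-(4-methoxyphenyl)-4-oxo-4H-chromen-8-yl]-4H-chromen-4-one (5,5''-dideoxy pentamethyl ether) | COc1ccc(cc1)-c1cc(=O)c2ccc(OC)c(c2o1)-c1c(OC)ccc2c(=O)cc(oc12)-c1ccc(OC)c(OC)c1 | intermediate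
14 | 5,5''-bis(trifluoroacetate) ester of 15 | COc1ccc(cc1)-c1cc(=O)c2c(OC(=O)C(F)(F)F)cc(OC)c(c2o1)-c1c(OC)cc(OC(=O)C(F)(F)F)c2c(=O)cc(oc12)-c1ccc(OC)c(OC)c1 | intermediate
15 | 2-(3,4-dimethoxyphenyl)-5-hydroxy-8-[5-hydroxy-7-methoxy-2-(4-methoxyphenyl)-4-oxo-4H-chromen-8-yl]-7-methoxy-4H-chromen-4-one | COc1ccc(cc1)-c1cc(=O)c2c(O)cc(OC)c(c2o1)-c1c(OC)cc(O)c2c(=O)cc(oc12)-c1ccc(OC)c(OC)c1 | intermediate
16 | 2-(3,4-dihydroxyphenyl)-8-[5,7-dihydroxy-2-(4-hydroxyphenyl)-4-oxo-4H-chromen-8-yl]-5,7-dihydroxy-4H-chromen-4-one | O=c1cc(-c2ccc(O)cc2)oc2c(-c3c(O)cc(O)c4c(=O)cc(-c5ccc(O)c(O)c5)oc34)c(O)cc(O)c12 | target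

**Totals**

Total step count: 9. Longest linear sequence: 9 steps (1 to 16; the aldehydes 4 and 11 and the boronic acid 7 are bought).

**Steps most likely to fail**

Step 8. Oxidation of the methoxy-bearing rings by the trivalent-iodine oxidant may compete with the directed metalation, or the reaction may stop after one of the two oxygenations. The fallback sets out from 13 and comes back at 16. The methyl ethers would be cleaved first (BBr3, CH2Cl2) to 2-(3,4-dihydroxyphenyl)-7-hydroxy-8-[7-hydroxy-2-(4-hydroxyphenyl)-4-oxo-4H-chromen-8-yl]-4H-chromen-4-one F1. Peracetylation (Ac2O, pyridine) would give its pentaacetate F2, in which every ring is electron-poor and resists the oxidant. The same ruthenium-catalysed oxygenation on F2 would give the pentaacetate 5,5''-bis(trifluoroacetate) F3. One acid hydrolysis (aq. HCl, THF, 60 °C) would remove all seven esters and give 16 directly, so 15 and step 9 are bypassed.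

Step 4. Protodeboronation of the boronic acid may outrun transmetalation onto the crowded arylpalladium bromide. The fallback sets out from 1 and 6 and comes back at 8. Bromine–lithium exchange on 1 (n-BuLi, 1.0 equiv, THF, −78 °C) would give 2,6-dimethoxyphenyllithium F4. ZnCl2 would convert it into 2,6-dimethoxyphenylzinc chloride F5, which cannot lose its metal by protonolysis under the anhydrous conditions and transmetalates faster. Negishi coupling of F5 with 6 (Pd2(dba)3, RuPhos (2-dicyclohexylphosphino-2',6'-diisopropoxybiphenyl), THF, 65 °C) would give 8; the arylzinc does not add to the pyranone.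

Step 5. Site control in the acylation may be lost (attack on ring B ortho to its methoxy), or AlCl3 may cleave non-chelated methyl ethers. The fallback sets out from 8 and comes back at 10, and brings the acetyl group in without a strong Lewis acid. Bromination with N-bromosuccinimide (MeCN, 0 °C → rt) on the most electron-rich ring would give 8-(3-bromo-2,6-dimethoxyphenyl)-7-methoxy-2-(4-methoxyphenyl)-4H-chromen-4-one F6. Stille coupling with tributyl(1-ethoxyvinyl)stannane (PdCl2(PPh3)2, toluene, 100 °C) would give 8-[3-(1-ethoxyvinyl)-2,6-dimethoxyphenyl]-7-methoxy-2-(4-methoxyphenyl)-4H-chromen-4-one F7. Dilute aq. HCl in THF would hydrolyse the enol ether to the ketone 9, isolated in this variant, and BCl3 (CH2Cl2, −78 → 0 °C) would cleave only the chelated methoxy to give 10.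

**Further compounds**

F1 | step 8 | 2-(3,4-dihydroxyphenyl)-7-hydroxy-8-[7-hydroxy-2-(4-hydroxyphenyl)-4-oxo-4H-chromen-8-yl]-4H-chromen-4-one | Oc1ccc(cc1)-c1cc(=O)c2ccc(O)c(c2o1)-c1c(O)ccc2c(=O)cc(oc12)-c1ccc(O)c(O)c1
F2 | step 8 | pentaacetate of F1 | CC(=O)Oc1ccc(cc1)-c1cc(=O)c2ccc(OC(C)=O)c(c2o1)-c1c(OC(C)=O)ccc2c(=O)cc(oc12)-c1ccc(OC(C)=O)c(OC(C)=O)c1
F3 | step 8 | 5,5''-bis(trifluoroacetoxy) derivative of pentaacetate F2 | CC(=O)Oc1ccc(cc1)-c1cc(=O)c2c(OC(=O)C(F)(F)F)cc(OC(C)=O)c(c2o1)-c1c(OC(C)=O)cc(OC(=O)C(F)(F)F)c2c(=O)cc(oc12)-c1ccc(OC(C)=O)c(OC(C)=O)c1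
F4 | step 4 | 2,6-dimethoxyphenyllithium | [Li]c1c(OC)cccc1OC
F5 | step 4 | 2,6-dimethoxyphenylzinc chloride | Cl[Zn]c1c(OC)cccc1OC
F6 | step 5 | 8-(3-bromo-2,6-dimethoxyphenyl)-7-methoxy-2-(4-methoxyphenyl)-4H-chromen-4-one | COc1ccc(cc1)-c1cc(=O)c2ccc(OC)c(c2o1)-c1c(OC)ccc(Br)c1OC
F7 | step 5 | 8-[3-(1-ethoxyvinyl)-2,6-dimethoxyphenyl]-7-methoxy-2-(4-methoxyphenyl)-4H-chromen-4-one | COc1ccc(cc1)-c1cc(=O)c2ccc(OC)c(c2o1)-c1c(OC)ccc(C(=C)OCC)c1OC
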